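**Retrosynthetic overview**
- The pyrrole is traced back to an N-tosyl-2,5-dihydropyrrole (loss of toluenesulfinate) and then to a 3-hydroxypyrrolidine (loss of water), so the aromatic oxidation level is reached without an oxidant.
- The hydroxypyrrolidine is cut at N1–C5 and C2–C3 into methyl N-tosylglycinate and hexacos-1-en-3-one. The only ring of the molecule closes in this annulation.
- The structural feature used: pyrrole C3 with its tricosyl chain maps onto the ketone carbon of the enone, C4–C5 onto its vinyl group, and N1–C2(CO2Me) onto a glycine ester.
- The enone comes from tetracosanoic acid through its Weinreb amide and vinylmagnesium bromide. The sulfonamide comes from glycine methyl ester hydrochloride and p-toluenesulfonyl chloride.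

Key step: step 4

Assumption: the target is achiral, so the two sp3 centres created in the annulation are carried as racemic, diastereomeric mixtures and no stereocontrol is attempted.

**Step 1**
Reactants: 1 tetracosanoic acid
Product: 3 N-methoxy-N-methyltetracosanamide, via acyl imidazolide 2 (not isolated)
Conditions: CDI (1.2 equiv), CH2Cl2, 40 °C; then MeNH(OMe)·HCl (1.5 equiv), 40 °C to rt
Reagents that add atoms: N,O-dimethylhydroxylamine hydrochloride, CNOC.Cl
Why: CDI activation to the acyl imidazolide (driven by loss of CO2) followed by aminolysis is a standard Weinreb amide synthesis; it suits the waxy acid in warm CH2Cl2, and the released imidazole takes up the HCl.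

**Step 2**
Reactants: 3 N-methoxy-N-methyltetracosanamide; 4 vinylmagnesium bromide
Product: 6 hexacos-1-en-3-one, via magnesium hemiaminal chelate 5 (not isolated)
Conditions: CH2=CHMgBr (1.5 equiv, 1 M in THF), THF, 0 °C to rt; inverse quench into cold 1 M aq HCl; used promptly
Reagents that add atoms: none
Why: In this Weinreb ketone synthesis the five-membered magnesium chelate 5 persists until work-up, which blocks a second vinyl addition, and the inverse acidic quench keeps the liberated N,O-dimethylhydroxylamine protonated so that it should not add to the new enone.

**Step 3**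
Reactants: 7 glycine methyl ester hydrochloride; 8 p-toluenesulfonyl chloride
Product: 9 methyl N-tosylglycinate
Conditions: Et3N (2.2 equiv), CH2Cl2, 0 °C to rt
Reagents that add atoms: none
Why: N-Sulfonylation of a primary amine with a sulfonyl chloride and Et3N is reliable, and the methyl ester is untouched under these mild conditions.

**Step 4**
Reactants: 6 hexacos-1-en-3-one; 9 methyl N-tosylglycinate
Product: 11 methyl 3-hydroxy-1-tosyl-3-tricosylpyrrolidine-2-carboxylate (racemic mixture of diastereomers), via keto sulfonamide 10 (not isolated)
Conditions: 9 (1.2 equiv), DBU (1.5 equiv), THF, 0 °C to rt (40 °C if needed to keep 6 dissolved)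
Reagents that add atoms: none
Why: DBU deprotonates the sulfonamide N–H of 9 and the nitrogen anion adds to the unsubstituted vinyl terminus of 6 (aza-Michael, N1–C5) to give keto sulfonamide 10; DBU then forms the ester enolate at the glycine carbon, now flanked by CO2Me and N-Ts, which attacks the ketone carbonyl in an intramolecular aldol (C2–C3). The closest known reaction type is the base-mediated annulation of N-sulfonylglycine esters with vinyl ketones that opens the classical route to 3-alkylpyrrole-2-carboxylates. The pyrrolidine ring closes in a 5-exo-trig mode, the enolate carbon attacking the C=O with the oxygen left outside the ring. The new stereocentres C2 and C3 form under reversible aldol conditions with only ring strain and an O–H···O=C hydrogen bond as bias, so a racemic diastereomer mixture is expected, and no control is needed because both centres become sp2 in the pyrrole. The step needs nitrogen to react before carbon and the aldol to win over Claisen-type attack of the ketone enolate on the ester: the first is secured by the much higher acidity of the sulfonamide N–H (which has one proton only and cannot add twice), the second by the weak, non-nucleophilic amidine base, which does not drive a methoxide-expelling acylation.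

**Step 5**
Reactants: 11 methyl 3-hydroxy-1-tosyl-3-tricosylpyrrolidine-2-carboxylate
Product: 13 methyl 1-tosyl-3-tricosyl-2,5-dihydro-1H-pyrrole-2-carboxylate (racemic), via dichlorophosphate ester 12 (not isolated)
Conditions: POCl3 (5 equiv), pyridine, 0 °C to rt
Reagents that add atoms: none
Why: POCl3 converts the tertiary alcohol into dichlorophosphate 12, from which pyridine removes a C4 proton in an E2 elimination (the classical POCl3–pyridine dehydration of tertiary alcohols); ester and sulfonamide stay in place, the C3 stereocentre is destroyed and C2 remains racemic.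

**Step 6**
Reactants: 13 methyl 1-tosyl-3-tricosyl-2,5-dihydro-1H-pyrrole-2-carboxylate
Product: 15 methyl 3-tricosyl-1H-pyrrole-2-carboxylate (target), via 2H-pyrrole 14 (not isolated)
Conditions: DBU (3 equiv), toluene, 80 °C
Reagents that add atoms: none
Why: In this E1cB-type eliminative aromatisation DBU removes the doubly activated C2–H (alpha to the ester and allylic), the dienolate expels p-toluenesulfinate from nitrogen to give 2H-pyrrole 14, and a base-mediated proton shift from C5 to nitrogen gives the aromatic 1H-pyrrole; DBU is non-nucleophilic, so the methyl ester is neither exchanged nor cleaved.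

**Compound list**
1 | tetracosanoic acid | CCCCCCCCCCCCCCCCCCCCCCCC(=O)O | starting material
2 | 1-(1H-imidazol-1-yl)tetracosan-1-one (acyl imidazolide) | CCCCCCCCCCCCCCCCCCCCCCCC(=O)n1ccnc1 | intermediate (not isolated)
3 | N-methoxy-N-methyltetracosanamide | CCCCCCCCCCCCCCCCCCCCCCCC(=O)N(C)OC | intermediate
4 | vinylmagnesium bromide | C=C[Mg]Br | starting material
5 | bromomagnesium 3-[methoxy(methyl)amino]hexacos-1-en-3-olate (tetrahedral chelate) | CCCCCCCCCCCCCCCCCCCCCCCC(C=C)(O[Mg]Br)N(C)OC | intermediate (not isolated)
6 | hexacos-1-en-3-one | CCCCCCCCCCCCCCCCCCCCCCCC(=O)C=C | intermediate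
7 | glycine methyl ester hydrochloride | COC(=O)CN.Cl | starting material
8 | p-toluenesulfonyl chloride | Cc1ccc(S(=O)(=O)Cl)cc1 | starting material
9 | methyl N-tosylglycinate | COC(=O)CNS(=O)(=O)c1ccc(C)cc1 | intermediate
10 | methyl N-(3-oxohexacosyl)-N-tosylglycinate | CCCCCCCCCCCCCCCCCCCCCCCC(=O)CCN(CC(=O)OC)S(=O)(=O)c1ccc(C)cc1 | intermediate (not isolated)
11 | methyl 3-hydroxy-1-tosyl-3-tricosylpyrrolidine-2-carboxylate (racemic, mixture of diastereomers) | CCCCCCCCCCCCCCCCCCCCCCCC1(O)CCN(S(=O)(=O)c2ccc(C)cc2)C1C(=O)OC | intermediate
12 | methyl 3-(dichlorophosphoryloxy)-1-tosyl-3-tricosylpyrrolidine-2-carboxylate | CCCCCCCCCCCCCCCCCCCCCCCC1(OP(=O)(Cl)Cl)CCN(S(=O)(=O)c2ccc(C)cc2)C1C(=O)OC | intermediate (not isolated)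
13 | methyl 1-tosyl-3-tricosyl-2,5-dihydro-1H-pyrrole-2-carboxylate (racemic) | CCCCCCCCCCCCCCCCCCCCCCCC1=CCN(S(=O)(=O)c2ccc(C)cc2)C1C(=O)OC | intermediate
14 | methyl 4-tricosyl-2H-pyrrole-5-carboxylate | CCCCCCCCCCCCCCCCCCCCCCCC1=CCN=C1C(=O)OC | intermediate (not isolated)
15 | methyl 3-tricosyl-1H-pyrrole-2-carboxylate | CCCCCCCCCCCCCCCCCCCCCCCc1cc[nH]c1C(=O)OC | target

**Step count**
Total: 6 steps. Longest linear sequence: 5 steps (steps 1, 2, 4, 5, 6); step 3 is a one-step side branch.

**Steps most likely to fail**

Step 4. The annulation may stall after the conjugate addition if the aldol closure stays on the open-chain side of its equilibrium, or the vinyl ketone may oligomerise under base before the sulfonamide captures it. The fallback builds the ring by a Barton–Zard pyrrole synthesis instead. It sets out from Weinreb amide 3: LiAlH4 in THF at 0 °C should give tetracosanal F1. A Henry addition of nitromethane (excess MeNO2, catalytic DBU, THF, rt) should then give racemic 1-nitropentacosan-2-ol F2. Dehydration with methanesulfonyl chloride and Et3N in CH2Cl2 at 0 °C should give (E)-1-nitropentacos-1-ene F3. Treatment of F3 with methyl isocyanoacetate (COC(=O)C[N+]#[C-]) and DBU in THF at rt should proceed by conjugate addition, closure onto the isocyanide carbon, loss of nitrite and tautomerisation. This places the chain at C3 and the ester at C2, and the fallback comes back to the route at target 15.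

Step 2. Conjugate addition of the liberated N,O-dimethylhydroxylamine or of a second equivalent of Grignard reagent to the fresh enone during quench, and oligomerisation on concentration, may erode the vinyl ketone. The fallback makes the acyl–vinyl bond by a neutral Stille acylation and sets out from acid 1. Oxalyl chloride with catalytic DMF in CH2Cl2 should give tetracosanoyl chloride F4. Coupling of F4 with tributyl(vinyl)stannane (Bu3SnCH=CH2) and catalytic PdCl2(PPh3)2 in toluene at 60 °C should give the enone with no amine or carbanion present. The fallback comes back to the route at compound 6.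

Step 5. Activation of the hindered tertiary alcohol may be slow, the β-hydroxy ester may ring-open by retro-aldol, or elimination may run toward C2 or into the side chain. The fallback changes the alkene-forming event to a β-elimination through the ester enolate and sets out from 11. Methanesulfonyl chloride and Et3N in CH2Cl2 at 0 °C (sulfene mesylation) should give methyl 3-(methylsulfonyloxy)-1-tosyl-3-tricosylpyrrolidine-2-carboxylate F5. DBU in toluene at rt should then eliminate mesylate across C2–C3 (E1cB) to give the conjugated methyl 1-tosyl-3-tricosyl-4,5-dihydro-1H-pyrrole-2-carboxylate F6. Heating F6 with DBU at 80–110 °C should deprotonate C4 to give the same dienolate that 13 gives in step 6; this loses toluenesulfinate and tautomerises, so the fallback comes back to the route at target 15.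

**Further compounds**
F1 | step 4 | tetracosanal | CCCCCCCCCCCCCCCCCCCCCCCC=O
F2 | step 4 | 1-nitropentacosan-2-ol (racemic) | CCCCCCCCCCCCCCCCCCCCCCCC(O)C[N+](=O)[O-]
F3 | step 4 | (E)-1-nitropentacos-1-ene | CCCCCCCCCCCCCCCCCCCCCCC/C=C/[N+](=O)[O-]
F4 | step 2 | tetracosanoyl chloride | CCCCCCCCCCCCCCCCCCCCCCCC(=O)Cl
F5 | step 5 | methyl 3-(methylsulfonyloxy)-1-tosyl-3-tricosylpyrrolidine-2-carboxylate (racemic, mixture of diastereomers) | CCCCCCCCCCCCCCCCCCCCCCCC1(OS(C)(=O)=O)CCN(S(=O)(=O)c2ccc(C)cc2)C1C(=O)OC
F6 | step 5 | methyl 1-tosyl-3-tricosyl-4,5-dihydro-1H-pyrrole-2-carboxylate | CCCCCCCCCCCCCCCCCCCCCCCC1=C(C(=O)OC)N(S(=O)(=O)c2ccc(C)cc2)CC1
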